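**Plan**
1. Retrosynthesis: the three MOM ethers are removed first. Ring C is then cut at C2–C3 and at O1–C8a in one stroke, giving an aryl methyl ketone (C3 as enol silane, fluorine on C8a) and 4-(methoxymethoxy)benzaldehyde (C2 and O1). The acetyl group is cut at C4–C4a, and the piperidine at C6–C2' and N–C6'.
2. Enabling feature: C8a of ring A is ortho to the C4 carbonyl and meta to both ring A oxygens (C5, C7). One ketone therefore makes C3 an enolate carbon and C8a–F an SNAr site, and the aldolate oxygen lands six atoms from C8a. The fluoride expelled desilylates the next enol silane.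
3. Forward order: ring A is bought (5-fluororesorcinol). The piperidine ring is built on C6 by sulfinimine addition and N-alkylation, the acetyl group is placed on C4a by ortho-lithiation, and ring C is closed last.
4. Stereochemistry: piperidine C2' (S) comes from (S)-tert-butanesulfinamide through a chelate-controlled aryl addition. Flavanone C2 (S) comes from a chiral ammonium cation in the aldol event. The 6- (not 8-) placement follows from the symmetry of the bis-MOM ether and the single C–F bond.

Key step: step 8

Remark: the SMILES is read as (2S) at the chromanone carbon and (2S) at the piperidine carbon; the target is isolated as the free base.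

**Step 1**
Reactants: 1 5-fluorobenzene-1,3-diol
Product: 2 1-fluoro-3,5-bis(methoxymethoxy)benzene
Conditions: MOMCl, iPr2NEt, CH2Cl2, 0 → 23 °C
Reagents that add atoms: chloromethyl methyl ether, COCCl
Why: Williamson-type O-alkylation of both phenols by the reactive α-chloro ether (MOM protection) should give a symmetric arene whose carbon between the two OMOM groups is the preferred lithiation site.

**Step 2**
Reactants: 3 (S)-2-methylpropane-2-sulfinamide; 4 5-chloropentanal
Product: 5 (S,E)-N-(5-chloropentylidene)-2-methylpropane-2-sulfinamide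
Conditions: CuSO4 (2 equiv), CH2Cl2, 23 °C
Reagents that add atoms: none
Why: Dehydrative condensation (sulfinimine formation) should give the E-aldimine with the sulfur stereocenter untouched.

**Step 3**
Reactants: 2 1-fluoro-3,5-bis(methoxymethoxy)benzene; 5 (S,E)-N-(5-chloropentylidene)-2-methylpropane-2-sulfinamide
Product: 8 (S)-N-[(1S)-5-chloro-1-[4-fluoro-2,6-bis(methoxymethoxy)phenyl]pentyl]-2-methylpropane-2-sulfinamide, via aryllithium 6 (not isolated), via arylmagnesium bromide 7 (not isolated)
Conditions: n-BuLi, Et2O, −20 → 0 °C; MgBr2·OEt2, −20 °C; then 5, CH2Cl2, −78 → −40 °C; aq. NH4Cl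
Reagents that add atoms: none
Why: Directed ortho-metalation at the carbon flanked by both OMOM groups, Li-to-Mg exchange and 1,2-addition of the aryl Grignard reagent to the N-tert-butanesulfinyl aldimine through the six-membered chelated chair (Mg on the sulfinyl oxygen, tert-butyl equatorial) should set the (S)-configured benzylic carbon, the minor diastereomer being removed by chromatography.

**Step 4**
Reactants: 8 (S)-N-[(1S)-5-chloro-1-[4-fluoro-2,6-bis(methoxymethoxy)phenyl]pentyl]-2-methylpropane-2-sulfinamide
Product: 9 (2S)-1-[(S)-tert-butylsulfinyl]-2-[4-fluoro-2,6-bis(methoxymethoxy)phenyl]piperidine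
Conditions: KN(SiMe3)2, THF, −78 → 23 °C
Reagents that add atoms: none
Why: Deprotonation of the sulfinamide N–H and intramolecular SN2 N-alkylation by the primary chloride (6-exo-tet) should close the piperidine ring without touching the benzylic stereocenter.

**Step 5**
Reactants: 9 (2S)-1-[(S)-tert-butylsulfinyl]-2-[4-fluoro-2,6-bis(methoxymethoxy)phenyl]piperidine
Product: 11 (2S)-2-[4-fluoro-2,6-bis(methoxymethoxy)phenyl]-1-methylpiperidine, via secondary amine 10 (not isolated)
Conditions: HCl (4 M in dioxane, 2.5 equiv), MeOH, 0 °C, 30 min; concentrate; then aq. CH2O, NaBH(OAc)3, Et3N, ClCH2CH2Cl, 23 °C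
Reagents that add atoms: formaldehyde, C=O
Why: Brief acidolysis of the S–N bond (sulfinamide cleavage, fast at 0 °C, whereas aryl MOM ethers need hours at higher temperature) followed by reductive amination with formaldehyde should install the N-methyl group with the stereocenter uninvolved.

**Step 6**
Reactants: 11 (2S)-2-[4-fluoro-2,6-bis(methoxymethoxy)phenyl]-1-methylpiperidine
Product: 13 1-[6-fluoro-2,4-bis(methoxymethoxy)-3-[(2S)-1-methylpiperidin-2-yl]phenyl]ethan-1-one, via aryllithium 12 (not isolated)
Conditions: n-BuLi, THF, −78 °C; then MeC(O)N(OMe)Me, −78 → −40 °C; aq. NH4Cl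
Reagents that add atoms: N-methoxy-N-methylacetamide, CC(=O)N(C)OC
Why: Directed ortho-metalation at the remaining activated position (between F and OMOM; the two candidates are identical by rotation about the aryl–piperidine bond) and Weinreb ketone synthesis should stop at the methyl ketone through the chelated tetrahedral intermediate, the low temperature preventing LiF loss to an aryne.

**Step 7**
Reactants: 13 1-[6-fluoro-2,4-bis(methoxymethoxy)-3-[(2S)-1-methylpiperidin-2-yl]phenyl]ethan-1-one
Product: 14 (2S)-2-[4-fluoro-2,6-bis(methoxymethoxy)-3-[1-(trimethylsilyloxy)ethenyl]phenyl]-1-methylpiperidine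
Conditions: LiN(SiMe3)2, THF, −78 °C; Me3SiCl, −78 → 0 °C; pentane, filtration, used crude
Reagents that add atoms: chlorotrimethylsilane, C[Si](C)(C)Cl
Why: Kinetic deprotonation of the only enolizable position and O-silylation (silyl enol ether formation) should give the enol silane, the amide base avoiding silyl triflates that would cleave MOM ethers.

**Step 8**
Reactants: 14 (2S)-2-[4-fluoro-2,6-bis(methoxymethoxy)-3-[1-(trimethylsilyloxy)ethenyl]phenyl]-1-methylpiperidine; 15 4-(methoxymethoxy)benzaldehyde
Product: 18 (2S)-5,7-bis(methoxymethoxy)-2-[4-(methoxymethoxy)phenyl]-6-[(2S)-1-methylpiperidin-2-yl]-2,3-dihydro-4H-chromen-4-one, via silyl aldol 16 (not isolated), via aldolate 17 (not isolated)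
Conditions: O-allyl-N-(9-anthracenylmethyl)cinchonidinium or -cinchoninium hydrogen difluoride (10 mol%, the pseudo-enantiomer appropriate to the required C2 configuration), 4 Å MS, CH2Cl2–THF, −78 → 23 °C; AcOH quench once 16 is consumed
Reagents that add atoms: none
Why: Proposed new method: bifluoride desilylates enol silane 14 (Me3SiF leaves) to a chiral ammonium enolate whose C3 adds to the aldehyde carbon of 15 (future C2); the aldolate oxygen (future O1), stored at low temperature as silyl ether 16 by silyl transfer from a further molecule of 14 and released as 17 on warming, attacks C8a ortho to the C4 ketone, and the Meisenheimer intermediate (charge taken up by the C4 carbonyl, the C5 and C7 oxygens being meta to C8a and not donating to it) expels fluoride, which desilylates the next molecule of 14 or 16. The closest known reaction types are the fluoride- or bifluoride-initiated Mukaiyama aldol addition catalysed by chiral quaternary ammonium salts, the intramolecular SNAr etherification of alkoxides on ortho-fluoroaryl ketones, and the fluoride-catalysed coupling of silyl ethers with activated aryl fluorides with loss of Me3SiF; their union in one fluoride-relay annulation is the new part. Ring C closes as a six-membered ring by addition–elimination at C8a (6-exo attack of O1 on the C8a=C8 bond of ring A, then loss of fluoride). C2 is set in the C–C bond formation by the chiral cation, which must expose the Si face of the aldehyde to the enolate to give 2S (the pseudo-enantiomer is chosen so that this face is favoured), and it passes through the ring closure unchanged because the C2–O1 bond is never broken. The step needs ring closure to outrun retro-aldol cleavage and E1cB dehydration of 17, which the silyl store 16, the aprotic medium free of alkali cations and the single ketone-activated C–F bond should secure, and the regiochemistry (6- and not 8-substituted flavanone) is fixed because only C8a carries a leaving group.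

**Step 9**
Reactants: 18 (2S)-5,7-bis(methoxymethoxy)-2-[4-(methoxymethoxy)phenyl]-6-[(2S)-1-methylpiperidin-2-yl]-2,3-dihydro-4H-chromen-4-one
Product: 19 (2S)-5,7-dihydroxy-2-(4-hydroxyphenyl)-6-[(2S)-1-methylpiperidin-2-yl]-2,3-dihydro-4H-chromen-4-one
Conditions: HCl (1.25 M in MeOH), 23 °C; then aq. NaHCO3 to pH 7
Reagents that add atoms: none
Why: Acid-catalysed transacetalisation of the three MOM ethers to methanol (acetal cleavage) should free the phenols, the non-basic medium at ambient temperature avoiding the base-mediated retro-oxa-Michael opening that would epimerise C2 and keeping the benzylic amine protonated.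

**Compound list**
1 | 5-fluorobenzene-1,3-diol | Oc1cc(O)cc(F)c1 | starting material
2 | 1-fluoro-3,5-bis(methoxymethoxy)benzene | COCOc1cc(F)cc(OCOC)c1 | intermediate
3 | (S)-2-methylpropane-2-sulfinamide | CC(C)(C)[S@](=O)N | starting material
4 | 5-chloropentanal | O=CCCCCCl | starting material
5 | (S,E)-N-(5-chloropentylidene)-2-methylpropane-2-sulfinamide | CC(C)(C)[S@](=O)/N=C/CCCCCl | intermediate
6 | [4-fluoro-2,6-bis(methoxymethoxy)phenyl]lithium | [Li]c1c(OCOC)cc(F)cc1OCOC | intermediate
7 | bromo[4-fluoro-2,6-bis(methoxymethoxy)phenyl]magnesium | Br[Mg]c1c(OCOC)cc(F)cc1OCOC | intermediate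
8 | (S)-N-[(1S)-5-chloro-1-[4-fluoro-2,6-bis(methoxymethoxy)phenyl]pentyl]-2-methylpropane-2-sulfinamide | CC(C)(C)[S@](=O)N[C@@H](CCCCCl)c1c(OCOC)cc(F)cc1OCOC | intermediate
9 | (2S)-1-[(S)-tert-butylsulfinyl]-2-[4-fluoro-2,6-bis(methoxymethoxy)phenyl]piperidine | CC(C)(C)[S@](=O)N1CCCC[C@H]1c1c(OCOC)cc(F)cc1OCOC | intermediate
10 | (2S)-2-[4-fluoro-2,6-bis(methoxymethoxy)phenyl]piperidine (hydrochloride in the flask) | N1CCCC[C@H]1c1c(OCOC)cc(F)cc1OCOC | intermediate
11 | (2S)-2-[4-fluoro-2,6-bis(methoxymethoxy)phenyl]-1-methylpiperidine | CN1CCCC[C@H]1c1c(OCOC)cc(F)cc1OCOC | intermediate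
12 | [6-fluoro-2,4-bis(methoxymethoxy)-3-[(2S)-1-methylpiperidin-2-yl]phenyl]lithium | CN1CCCC[C@H]1c1c(OCOC)cc(F)c([Li])c1OCOC | intermediate
13 | 1-[6-fluoro-2,4-bis(methoxymethoxy)-3-[(2S)-1-methylpiperidin-2-yl]phenyl]ethan-1-one | CN1CCCC[C@H]1c1c(OCOC)cc(F)c(C(C)=O)c1OCOC | intermediate
14 | (2S)-2-[4-fluoro-2,6-bis(methoxymethoxy)-3-[1-(trimethylsilyloxy)ethenyl]phenyl]-1-methylpiperidine | CN1CCCC[C@H]1c1c(OCOC)cc(F)c(C(=C)O[Si](C)(C)C)c1OCOC | intermediate
15 | 4-(methoxymethoxy)benzaldehyde | COCOc1ccc(C=O)cc1 | starting material
16 | (3S)-1-[6-fluoro-2,4-bis(methoxymethoxy)-3-[(2S)-1-methylpiperidin-2-yl]phenyl]-3-[4-(methoxymethoxy)phenyl]-3-(trimethylsilyloxy)propan-1-one | CN1CCCC[C@H]1c1c(OCOC)cc(F)c(C(=O)C[C@H](O[Si](C)(C)C)c2ccc(OCOC)cc2)c1OCOC | intermediate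
17 | (1S)-3-[6-fluoro-2,4-bis(methoxymethoxy)-3-[(2S)-1-methylpiperidin-2-yl]phenyl]-1-[4-(methoxymethoxy)phenyl]-3-oxopropan-1-olate (ammonium aldolate) | CN1CCCC[C@H]1c1c(OCOC)cc(F)c(C(=O)C[C@H]([O-])c2ccc(OCOC)cc2)c1OCOC | intermediate
18 | (2S)-5,7-bis(methoxymethoxy)-2-[4-(methoxymethoxy)phenyl]-6-[(2S)-1-methylpiperidin-2-yl]-2,3-dihydro-4H-chromen-4-one | CN1CCCC[C@H]1c1c(OCOC)cc2c(c1OCOC)C(=O)C[C@@H](c1ccc(OCOC)cc1)O2 | intermediate
19 | (2S)-5,7-dihydroxy-2-(4-hydroxyphenyl)-6-[(2S)-1-methylpiperidin-2-yl]-2,3-dihydro-4H-chromen-4-one | CN1CCCC[C@H]1c1c(O)cc2c(c1O)C(=O)C[C@@H](c1ccc(O)cc1)O2 | target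

**Step count and risks**
Total steps: 9. Longest linear sequence: 8 steps (1 → 2 → 8 → 9 → 11 → 13 → 14 → 18 → 19); step 2 is the one-step side branch.

Steps most likely to fail:

1. Step 8 (proposed new method). The aldol addition may be reversible before ring closure, eroding the enantioselectivity. The aldolate may dehydrate to an open-chain enone that cannot cyclise. The ion pair may discriminate the aldehyde faces weakly. Residual fluoride may epimerise C2 of the product by ring opening if the quench is late. The fallback sets out from 14 and comes back at 18. 14 and 15 are joined by a Mukaiyama aldol addition under SiCl4 activated by a chiral 1,1'-binaphthyl-2,2'-diamine-derived bisphosphoramide (5 mol%, iPr2NEt, CH2Cl2, −78 °C; aqueous KF/NaHCO3 work-up). This should give the isolated (3S)-1-[6-fluoro-2,4-bis(methoxymethoxy)-3-[(2S)-1-methylpiperidin-2-yl]phenyl]-3-hydroxy-3-[4-(methoxymethoxy)phenyl]propan-1-one F1. Deprotonation with NaH in THF (0 → 40 °C) then closes ring C by intramolecular SNAr to 18.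

2. Step 3. Deprotonation may compete at the carbon between F and OMOM, giving the wrong regiochemistry and aryne decomposition. The hindered aryl nucleophile may deprotonate the aldimine instead of adding. An open transition state may lower or reverse the facial selectivity (if only the sense is reversed, the (R)-sulfinamide is used). The fallback sets out from 1 and comes back at 8. 1 is iodinated between the hydroxyl groups (I2, NaHCO3, H2O, 0 °C) to 5-fluoro-2-iodobenzene-1,3-diol F2. This is protected (MOMCl, iPr2NEt) as 5-fluoro-2-iodo-1,3-bis(methoxymethoxy)benzene F3. Iodine–magnesium exchange (iPrMgCl·LiCl, THF, −20 °C) gives chloro[4-fluoro-2,6-bis(methoxymethoxy)phenyl]magnesium F4, which is added to 5 in CH2Cl2 at −78 °C to give 8. The halogen fixes the site of metalation, and a true Grignard reagent favours the chelated transition state.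

3. Step 6. Proton transfer from the acetyl group of the amide to the hindered aryllithium may return 11. Warming before acylation may cause loss of LiF to an aryne. The fallback sets out from 11 and comes back at 13. Aryllithium 12 is quenched at −78 °C with acetaldehyde, a faster and less enolisable electrophile, to give 1-[6-fluoro-2,4-bis(methoxymethoxy)-3-[(2S)-1-methylpiperidin-2-yl]phenyl]ethan-1-ol F5 as carbinol epimers. Swern oxidation ((COCl)2, DMSO, Et3N, −78 °C) converts it to 13.

**Further compounds**
F1 | step 8 | (3S)-1-[6-fluoro-2,4-bis(methoxymethoxy)-3-[(2S)-1-methylpiperidin-2-yl]phenyl]-3-hydroxy-3-[4-(methoxymethoxy)phenyl]propan-1-one | CN1CCCC[C@H]1c1c(OCOC)cc(F)c(C(=O)C[C@H](O)c2ccc(OCOC)cc2)c1OCOC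
F2 | step 3 | 5-fluoro-2-iodobenzene-1,3-diol | Oc1cc(F)cc(O)c1I
F3 | step 3 | 5-fluoro-2-iodo-1,3-bis(methoxymethoxy)benzene | COCOc1cc(F)cc(OCOC)c1I
F4 | step 3 | chloro[4-fluoro-2,6-bis(methoxymethoxy)phenyl]magnesium | Cl[Mg]c1c(OCOC)cc(F)cc1OCOC
F5 | step 6 | 1-[6-fluoro-2,4-bis(methoxymethoxy)-3-[(2S)-1-methylpiperidin-2-yl]phenyl]ethan-1-ol | CN1CCCC[C@H]1c1c(OCOC)cc(F)c(C(C)O)c1OCOC
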